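**The gap.** I could not read amber off any earlier run, since winter, the hottest of them at 40 °C, stayed below amber's 60 °C.

| flask | starting material | reagent | temperature | remark | time |
|---|---|---|---|---|---|
| noon | 0.88 M | 1.2 M | 15 °C | run made earlier |  |
| winter | 0.88 M | 2.6 M | 40 °C | run made earlier |  |
| summer | 1.8 M | 1.76 M | 15 °C | run made earlier |  |
| amber | 0.88 M | 1.76 M | 60 °C |  | 20 h |
| grey | 0.88 M | 1.76 M | 20 °C |  | 20 h |
| teal | 0.88 M | 1.76 M | 40 °C |  | 20 h |

| run | time / h | target / % |
|---|---|---|
| noon | 20.0 | 0 |
| noon | 30.0 | 0.8 |
| noon | 50.0 | 0.3 |
| noon | 72.0 | 0.8 |
| noon | 144 | 3.4 |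
| noon | 240 | 7.7 |
| winter | 10.0 | 14.7 |
| winter | 20.0 | 36.9 |
| winter | 30.0 | 55.7 |
| winter | 40.0 | 69.0 |
| winter | 60.0 | 84.9 |
| winter | 72.0 | 90.3 |
| summer | 20.0 | 0.9 |
| summer | 60.0 | 1.3 |
| summer | 120 | 3.6 |
| summer | 144 | 5.0 |
| summer | 240 | 10.2 |

(scatter of a reading: 0.3 percentage points)

1. which flask leads in amount of target, in percent of the starting material charged ("all alike" within 1.5 percentage points) (amber / grey / teal / all alike)
2. how much target is there at the end, in percent of the starting material charged: amber
3. how much target is there at the end, in percent of the starting material charged: grey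
4. how much target is there at the end, in percent of the starting material charged: teal



**A lag.** Winter went from 14.7% at 10.0 h to 36.9% at 20.0 h, more than doubling, so I took two steps in a row. From noon to summer at 240 h, target rose 1.32 times for c(reagent) up 1.47 times and c(starting material) up 2.05 times, so I scaled percentages by c(reagent).

**One clock.** Amber, grey and teal share their charges. If heat speeds both steps alike, they are one curve on a stretched time axis. Summer at 240 h held 0.694 of winter's target at 10.0 h, and its c(reagent) was 0.677 of winter's, so the two stood at one stage. The factor between winter's clock and summer's was then 24.0. As an Arrhenius law this gives 95.4 kJ mol⁻¹, the clock energy, meaning the activation energy of this exchange of hours between temperatures. But that is one pair of readings. Noon against winter gives 0.524 for a reagent ratio of 0.462, so the factor may be a little high.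

**Three estimates.** Teal shares winter's temperature, so proportion gives 25.0%. But winter grew only 2.51 times over those hours, against 4 for a square law, so it was already bending and I held this as a floor. Grey's 20 h equal 1.97 times as many summer hours, and the square law from summer's 5.0% at 144 h gives 0.375%, again low if bending has begun. Amber's clock runs 9.02 times faster than teal's. Scaled by reagent, that is 122 h of winter, and winter's tail at 0.0369 h⁻¹ extends to 98.5%. I held that as high, since amber has 2.00 equivalents of reagent against winter's 2.95, so its c(reagent) falls by a larger share.

**The forecast.** It named amber, with amber 98.5%, grey 0.5% and teal 29%, on the ground that “The percent yield rises about in proportion to reagent”. It stood above my floors for teal and grey, and I agreed on the order.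

**The flasks.** Amber led with 95.9%, ahead of teal at 27.4% and grey at 0.463%, under this scheme:

    intermediate → target (k = 0.0971 h⁻¹, Ea = 92.0 kJ mol⁻¹)
    2 starting material → self-condensation product (k = 2.21 × 10⁻⁴ L mol⁻¹ h⁻¹, Ea = 106 kJ mol⁻¹)
    starting material + reagent → intermediate + by-product (k = 0.0193 L mol⁻¹ h⁻¹, Ea = 94.0 kJ mol⁻¹)
    (constants at 40 °C)

In amber, the half-life of intermediate going to target, 0.86 h at 2.60 h, was shorter than the 4.5 h of starting material on its step with reagent at 20.0 h, the rate-limiting step, and the activation energies of these steps differ by 2.00 kJ mol⁻¹. By the clock energy, amber's 20 h count as 180 h of teal, which held 97.3% at 200 h. Grey's 200 h count as 16.4 h of teal, which held 10.3% at 10.0 h and 27.4% at 20.0 h, and grey stood at 23.0%.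

The runs come from a simulation with constants of no real substance; the scatter is artificial.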